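**Strategy**

The 2'-oxygen of ring B is installed late, by a carboxyl group placed on C3 of ring C. The C2=C3 double bond holds this carboxyl cis to the aryl ring, so one of its oxygens can reach the unhindered ring B ortho carbon, which is C2' of the target and lies para to the C5' methoxy group. A single anodic oxidation forms the C2'–O bond and closes a six-membered lactone that masks the phenol. Its substrate is a 2-(3,4-dimethoxyphenyl)-8-methoxychromone-3-carboxylic acid whose ring A is deactivated as the 5,7-diacetate. Afterwards tert-butoxide opens the lactone, the phenols are capped as benzyl ethers, and the carboxyl carbon leaves as CO2.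

Key step: step 6

Remark on numbering: flavone numbering is used; the ring B carbon that is oxidized is C6' of the 3,4-dimethoxyphenyl group in 7–12 and is C2' in 13–18. The target has no stereocentre.

Remark on design: a free 2'-phenol next to a free C3 carboxyl closes back to the lactone, so the acid is released only after the 2'-oxygen is etherified. The pyrone ring is never opened while a second ortho oxygen of ring A or the 2'-oxygen is free, which excludes Wessely–Moser-type isomerization. Ring A carries benzyl ethers wherever strong base is used and acetates only for the electrolysis.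

**Route**

Step 1
Reactants: 1 iretol (2-methoxybenzene-1,3,5-triol)
Product: 3 1-(2,4,6-trihydroxy-3-methoxyphenyl)ethan-1-one, via ketiminium chloride 2 (not isolated)
Conditions: MeCN, ZnCl2, HCl (g), Et2O, 0 °C; then H2O, 100 °C
Reagents that add atoms: acetonitrile CC#N; water O
Why: Houben–Hoesch acylation of a phloroglucinol-type arene; the two open ring positions of 1 are equivalent by symmetry, so hydrolysis of the iminium salt should give a single ketone.

Step 2
Reactants: 3 1-(2,4,6-trihydroxy-3-methoxyphenyl)ethan-1-one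
Product: 4 1-[4,6-bis(benzyloxy)-2-hydroxy-3-methoxyphenyl]ethan-1-one
Conditions: BnBr (2.1 equiv), K2CO3, acetone, reflux
Reagents that add atoms: benzyl bromide BrCc1ccccc1
Why: Williamson etherification should take the unchelated 4-OH (para to the acetyl group) and then the less hindered 6-OH, while the 2-OH, wedged between the methoxy and acetyl groups and held in the carbonyl hydrogen bond, should stay free.

Step 3
Reactants: 4 1-[4,6-bis(benzyloxy)-2-hydroxy-3-methoxyphenyl]ethan-1-one; 5 3,4-dimethoxybenzoyl chloride
Product: 7 5,7-bis(benzyloxy)-2-(3,4-dimethoxyphenyl)-8-methoxy-4H-chromen-4-one, via 1,3-diketone 6 (not isolated)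
Conditions: LiN(SiMe3)2 (3.2 equiv), THF, −78 to −10 °C; 5, −78 °C to rt; aq. HCl; then TsOH·H2O (cat.), toluene, 90 °C
Reagents that add atoms: none
Why: C-aroylation of the phenoxide–enolate dianion (a Claisen-type condensation, the one-pot equivalent of a Baker–Venkataraman sequence) followed by acid-catalysed cyclodehydration; only one phenol is free, so only the 8-methoxy flavone can form.

Step 4
Reactants: 7 5,7-bis(benzyloxy)-2-(3,4-dimethoxyphenyl)-8-methoxy-4H-chromen-4-one
Product: 9 5,7-bis(benzyloxy)-2-(3,4-dimethoxyphenyl)-8-methoxy-4-oxo-4H-chromene-3-carboxylic acid, via 3-lithioflavone 8 (not isolated)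
Conditions: LiN(i-Pr)2 (1.5 equiv), THF, −78 °C; CO2 (gas), −78 °C to rt; aq. HCl, 0 °C
Reagents that add atoms: carbon dioxide O=C=O
Why: directed lithiation of a flavone at C3, its only vinylic C–H and the one next to the coordinating C4 carbonyl, followed by carboxylation of the vinyllithium.

Step 5
Reactants: 9 5,7-bis(benzyloxy)-2-(3,4-dimethoxyphenyl)-8-methoxy-4-oxo-4H-chromene-3-carboxylic acid
Product: 12 5,7-diacetoxy-2-(3,4-dimethoxyphenyl)-8-methoxy-4-oxo-4H-chromene-3-carboxylic acid, via dihydroxy acid 10 (not isolated), via mixed anhydride 11 (not isolated)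
Conditions: H2 (1 atm), Pd/C (10 wt %), THF–EtOAc, rt; filter, concentrate; Ac2O, pyridine, DMAP (cat.), 0 °C to rt; then THF–H2O, rt
Reagents that add atoms: acetic anhydride CC(=O)OC(C)=O
Why: hydrogenolysis of the two aryl benzyl ethers and acetylation of both phenols are standard, and the carboxylic–acetic mixed anhydride formed alongside should be hydrolysed by the aqueous quench much faster than the aryl acetates.

Step 6
Reactants: 12 5,7-diacetoxy-2-(3,4-dimethoxyphenyl)-8-methoxy-4-oxo-4H-chromene-3-carboxylic acid
Product: 13 2,3,11-trimethoxy-6,7-dioxo-6H,7H-chromeno[4,3-b]chromene-8,10-diyl diacetate (the 5,7-diacetoxy-8,4',5'-trimethoxyflavone whose C3 carbonyl is bonded through oxygen to C2')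
Conditions: undivided cell, graphite anode, Pt cathode, n-Bu4NBF4 (0.1 M), 2,6-lutidine (0.5 equiv), MeCN–HFIP (4:1), constant current (about 5 mA cm−2, 2.2–2.5 F mol−1), rt
Reagents that add atoms: none
Why: With part of the acid deprotonated by 2,6-lutidine, the carboxylate (or ring B, the most electron-rich arene once ring A carries two acetates) loses one electron at the carbon anode; the acyloxy radical (or, equivalently, the carboxylate and the ring B radical cation) joins O to C6', and loss of a second electron and a proton restores aromaticity while the cathode reduces protons to H2. The closest known reaction type is the anodic dehydrogenative lactonization of biaryl-2-carboxylic acids to benzo[c]chromen-6-ones, the C2=C3 bond of ring C here holding aryl and carboxyl cis in the same 1,4-relationship. The six-membered lactone closes by 6-endo-trig attack of oxygen on the ortho carbon; 5-exo attack at C1' would lead to a spiro lactone that is expected to drain into the same product by 1,2-acyloxy shift. No stereocentre is formed. The step needs site selectivity for C6' over C2' and chemoselectivity for ring B over ring A: C6' is flanked only by H and lies para to the 3'-methoxy group, whereas C2' is wedged between C1' and that methoxy group, and the 5,7-diacetate removes the electron-rich 5,8-dioxygenated pattern of ring A that would otherwise be oxidized to a quinone. HFIP stabilizes the cationic intermediates and, being non-nucleophilic, leaves the acetates in place.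

Step 7
Reactants: 13 2,3,11-trimethoxy-6,7-dioxo-6H,7H-chromeno[4,3-b]chromene-8,10-diyl diacetate
Product: 15 tert-butyl 5,7-bis(benzyloxy)-2-[2-(benzyloxy)-4,5-dimethoxyphenyl]-8-methoxy-4-oxo-4H-chromene-3-carboxylate, via tripotassium triphenoxide 14 (not isolated)
Conditions: KOt-Bu (3.3 equiv), THF, −20 to 0 °C; then BnBr (4 equiv), n-Bu4NI (cat.), DMF, 0 to 45 °C
Reagents that add atoms: potassium tert-butoxide CC(C)(C)[O-].[K+]; benzyl bromide BrCc1ccccc1
Why: alkoxide opening of an aryl (biaryl-type) lactone by acyl substitution, with the bulky tert-butoxide unable to add to the fully substituted C2, also cleaves both aryl acetates; Williamson benzylation of the three phenoxides then fixes the open form, which has no free carboxylate and a poor tert-butoxide leaving group and so should not close back.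

Step 8
Reactants: 15 tert-butyl 5,7-bis(benzyloxy)-2-[2-(benzyloxy)-4,5-dimethoxyphenyl]-8-methoxy-4-oxo-4H-chromene-3-carboxylate
Product: 17 5,7-bis(benzyloxy)-2-[2-(benzyloxy)-4,5-dimethoxyphenyl]-8-methoxy-4H-chromen-4-one, via free acid 16 (not isolated)
Conditions: TFA–CH2Cl2 (1:4), 0 °C to rt; evaporate; Ag2CO3 (10 mol %), AcOH (5 mol %), DMSO, 120 °C
Reagents that add atoms: none
Why: acidolysis of the tert-butyl ester (E1 loss of 2-methylpropene) followed by silver-catalysed protodecarboxylation of a doubly ortho-substituted heteroaromatic carboxylic acid; the 2'-benzyl ether blocks relactonization and the pyrone ring stays closed throughout.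

Step 9
Reactants: 17 5,7-bis(benzyloxy)-2-[2-(benzyloxy)-4,5-dimethoxyphenyl]-8-methoxy-4H-chromen-4-one
Product: 18 5,7-dihydroxy-2-(2-hydroxy-4,5-dimethoxyphenyl)-8-methoxy-4H-chromen-4-one (CNP0497620.0)
Conditions: H2 (1 atm), Pd/C (10 wt %), THF–MeOH, rt
Reagents that add atoms: none
Why: hydrogenolysis of three aryl benzyl ethers under neutral conditions should free the phenols without the acid or base that could open the pyrone ring of a 5,2'-dihydroxyflavone.

**Compound list**

1 | iretol (2-methoxybenzene-1,3,5-triol) | COc1c(O)cc(O)cc1O | starting material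
2 | 1-(2,4,6-trihydroxy-3-methoxyphenyl)ethan-1-iminium chloride | CC(=[NH2+])c1c(O)cc(O)c(OC)c1O.[Cl-] | intermediate
3 | 1-(2,4,6-trihydroxy-3-methoxyphenyl)ethan-1-one | CC(=O)c1c(O)cc(O)c(OC)c1O | intermediate
4 | 1-[4,6-bis(benzyloxy)-2-hydroxy-3-methoxyphenyl]ethan-1-one | CC(=O)c1c(OCc2ccccc2)cc(OCc2ccccc2)c(OC)c1O | intermediate
5 | 3,4-dimethoxybenzoyl chloride | COc1ccc(C(Cl)=O)cc1OC | starting material
6 | 1-[4,6-bis(benzyloxy)-2-hydroxy-3-methoxyphenyl]-3-(3,4-dimethoxyphenyl)propane-1,3-dione | COc1ccc(C(=O)CC(=O)c2c(OCc3ccccc3)cc(OCc3ccccc3)c(OC)c2O)cc1OC | intermediate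
7 | 5,7-bis(benzyloxy)-2-(3,4-dimethoxyphenyl)-8-methoxy-4H-chromen-4-one | COc1ccc(-c2cc(=O)c3c(OCc4ccccc4)cc(OCc4ccccc4)c(OC)c3o2)cc1OC | intermediate
8 | [5,7-bis(benzyloxy)-2-(3,4-dimethoxyphenyl)-8-methoxy-4-oxo-4H-chromen-3-yl]lithium | COc1ccc(-c2oc3c(OC)c(OCc4ccccc4)cc(OCc4ccccc4)c3c(=O)c2[Li])cc1OC | intermediate
9 | 5,7-bis(benzyloxy)-2-(3,4-dimethoxyphenyl)-8-methoxy-4-oxo-4H-chromene-3-carboxylic acid | COc1ccc(-c2oc3c(OC)c(OCc4ccccc4)cc(OCc4ccccc4)c3c(=O)c2C(=O)O)cc1OC | intermediate
10 | 2-(3,4-dimethoxyphenyl)-5,7-dihydroxy-8-methoxy-4-oxo-4H-chromene-3-carboxylic acid | COc1ccc(-c2oc3c(OC)c(O)cc(O)c3c(=O)c2C(=O)O)cc1OC | intermediate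
11 | acetic 5,7-diacetoxy-2-(3,4-dimethoxyphenyl)-8-methoxy-4-oxo-4H-chromene-3-carboxylic anhydride | COc1ccc(-c2oc3c(OC)c(OC(C)=O)cc(OC(C)=O)c3c(=O)c2C(=O)OC(C)=O)cc1OC | intermediate
12 | 5,7-diacetoxy-2-(3,4-dimethoxyphenyl)-8-methoxy-4-oxo-4H-chromene-3-carboxylic acid | COc1ccc(-c2oc3c(OC)c(OC(C)=O)cc(OC(C)=O)c3c(=O)c2C(=O)O)cc1OC | intermediate
13 | 2,3,11-trimethoxy-6,7-dioxo-6H,7H-chromeno[4,3-b]chromene-8,10-diyl diacetate | COc1cc2c(cc1OC)oc(=O)c1c(=O)c3c(OC(C)=O)cc(OC(C)=O)c(OC)c3oc12 | intermediate
14 | tripotassium salt of tert-butyl 5,7-dihydroxy-2-(2-hydroxy-4,5-dimethoxyphenyl)-8-methoxy-4-oxo-4H-chromene-3-carboxylate (three phenoxides) | COc1cc([O-])c(-c2oc3c(OC)c([O-])cc([O-])c3c(=O)c2C(=O)OC(C)(C)C)cc1OC.[K+].[K+].[K+] | intermediate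
15 | tert-butyl 5,7-bis(benzyloxy)-2-[2-(benzyloxy)-4,5-dimethoxyphenyl]-8-methoxy-4-oxo-4H-chromene-3-carboxylate | COc1cc(OCc2ccccc2)c(-c2oc3c(OC)c(OCc4ccccc4)cc(OCc4ccccc4)c3c(=O)c2C(=O)OC(C)(C)C)cc1OC | intermediate
16 | 5,7-bis(benzyloxy)-2-[2-(benzyloxy)-4,5-dimethoxyphenyl]-8-methoxy-4-oxo-4H-chromene-3-carboxylic acid | COc1cc(OCc2ccccc2)c(-c2oc3c(OC)c(OCc4ccccc4)cc(OCc4ccccc4)c3c(=O)c2C(=O)O)cc1OC | intermediate
17 | 5,7-bis(benzyloxy)-2-[2-(benzyloxy)-4,5-dimethoxyphenyl]-8-methoxy-4H-chromen-4-one | COc1cc(OCc2ccccc2)c(-c2cc(=O)c3c(OCc4ccccc4)cc(OCc4ccccc4)c(OC)c3o2)cc1OC | intermediate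
18 | 5,7-dihydroxy-2-(2-hydroxy-4,5-dimethoxyphenyl)-8-methoxy-4H-chromen-4-one | COc1cc(O)c(-c2cc(=O)c3c(O)cc(O)c(OC)c3o2)cc1OC | target

**Totals and risks**

Total step count: 9. Longest linear sequence: 9 steps (1 to 18).

Steps most likely to fail:

1. Step 6 (anodic lactonization). Electron loss may occur at the wrong place: ipso attack at C1' with loss of the para methoxy methyl group, oxidation of ring A, or Kolbe-type loss of CO2 from the acyloxy radical. The anode may also passivate. The fallback replaces outer-sphere electron transfer by carboxylate-directed C–H activation: Pd(OAc)2 (cat.), PhI(OAc)2, N-acetylglycine, KOAc, t-BuOH, 80 °C. Cyclopalladation at the less hindered C6'–H, oxidation to tetravalent palladium and C–O reductive elimination should give the same lactone. It sets out from 12 and returns at 13, and makes no new compound (F0).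

2. Step 7 (lactone opening and capping). Acyl substitution by the bulky alkoxide at the hindered lactone carbonyl may be incomplete, or the 2'-phenoxide may close back onto the ester before it is benzylated. The fallback sets out from 13 and uses the small nucleophile hydroxide, which gives a carboxylate that cannot relactonize in base: LiOH (6 equiv), THF–H2O, 0 °C, should give the tetralithium salt F1. After removal of the solvents, BnBr and Cs2CO3 in DMF at 50 °C should alkylate the three phenoxides and the carboxylate to the benzyl ester F2. LiI in EtOAc at reflux should then cleave only the benzyl ester, by SN2 attack of iodide at its benzylic carbon, and acidification returns the route at acid 16 (decarboxylation stage of step 8).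

3. Step 4 (C3 lithiation and carboxylation). Deprotonation may compete at a benzylic OCH2 group or on ring B, or the amide base may add to the pyrone, leaving unchanged 7 or ring-opened material. The fallback introduces the carboxyl before the pyrone is built and sets out from 4. Claisen condensation with dibenzyl carbonate (NaH, THF, at most 40 °C, kept mild to avoid closure to a 4-hydroxycoumarin) should give the benzyl β-keto ester F3. Aroylation with 5 (K2CO3, acetone, reflux) should give the triketone F4, which TsOH (cat., toluene, 80 °C) should cyclodehydrate to the benzyl flavone-3-carboxylate F5. Hydrogenolysis (H2, Pd/C, THF–EtOAc) removes all three benzyl groups and returns the route at 10 (acetylation stage of step 5).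

Further compounds
F0 | step 6 | none | none
F1 | step 7 | tetralithium 2-(4,5-dimethoxy-2-oxidophenyl)-8-methoxy-5,7-dioxido-4-oxo-4H-chromene-3-carboxylate | COc1cc([O-])c(-c2oc3c(OC)c([O-])cc([O-])c3c(=O)c2C(=O)[O-])cc1OC.[Li+].[Li+].[Li+].[Li+]
F2 | step 7 | benzyl 5,7-bis(benzyloxy)-2-[2-(benzyloxy)-4,5-dimethoxyphenyl]-8-methoxy-4-oxo-4H-chromene-3-carboxylate | COc1cc(OCc2ccccc2)c(-c2oc3c(OC)c(OCc4ccccc4)cc(OCc4ccccc4)c3c(=O)c2C(=O)OCc2ccccc2)cc1OC
F3 | step 4 | benzyl 3-[4,6-bis(benzyloxy)-2-hydroxy-3-methoxyphenyl]-3-oxopropanoate | O=C(CC(=O)c1c(OCc2ccccc2)cc(OCc2ccccc2)c(OC)c1O)OCc1ccccc1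
F4 | step 4 | benzyl 2-[4,6-bis(benzyloxy)-2-hydroxy-3-methoxybenzoyl]-3-(3,4-dimethoxyphenyl)-3-oxopropanoate | COc1ccc(C(=O)C(C(=O)OCc2ccccc2)C(=O)c2c(OCc3ccccc3)cc(OCc3ccccc3)c(OC)c2O)cc1OC
F5 | step 4 | benzyl 5,7-bis(benzyloxy)-2-(3,4-dimethoxyphenyl)-8-methoxy-4-oxo-4H-chromene-3-carboxylate | COc1ccc(-c2oc3c(OC)c(OCc4ccccc4)cc(OCc4ccccc4)c3c(=O)c2C(=O)OCc2ccccc2)cc1OC
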